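| setting | Saturday's | Wednesday's | Monday's | flask |
|---|---|---|---|---|
| starting material | 0.0020 M | 0.0020 M | 0.0030 M | 0.0020 M |
| partner | 1.2 mM | 4.8 mM | 2.4 mM | 2.40 mM |
| remark | run made earlier | run made earlier | run made earlier |  |
| time |  |  |  | 10 min |

| run | time / min | starting material / % | target / % |
|---|---|---|---|
| Saturday's | 0.833 | 15.9 | 2.6 |
| Saturday's | 2.50 | 15.7 | 2.3 |
| Saturday's | 4.00 | 15.9 | 2.4 |
| Saturday's | 6.00 | 15.7 | 2.2 |
| Saturday's | 10.0 | 15.6 | 2.5 |
| Saturday's | 12.0 | 15.6 | 2.5 |
| Wednesday's | 1.00 | 1.0 | 6.5 |
| Wednesday's | 1.50 | 1.1 | 6.1 |
| Wednesday's | 2.50 | 0.4 | 6.6 |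
| Wednesday's | 4.00 | 0.6 | 6.9 |
| Wednesday's | 8.00 | 0.1 | 7.3 |
| Wednesday's | 12.0 | 0.8 | 7.1 |
| Monday's | 1.00 | 10.9 | 3.3 |
| Monday's | 3.00 | 10.7 | 3.4 |
| Monday's | 6.00 | 10.5 | 3.4 |
| Monday's | 8.00 | 9.9 | 2.9 |
| Monday's | 12.0 | 10.0 | 3.2 |

(standard deviation of a reading: 0.3 percentage points)

- the earlier runs were read with a standard deviation of 0.3 percentage points
- the reaction counts as stopped when no species that holds the starting material changes by six tenths of a point or more over the second half of the time

1. the state of affairs at 10 min: stopped, and by what, or still going (it is still moving / the partner has run out first / all of the starting material has reacted / forward and back rates have come level)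
2. part of the starting material gone at 10 min
3. the target standing at 10 min, as a percentage of the starting material charged
4. the side product standing at 10 min, as a percentage of the starting material charged

Nearly level curves are the easy case: each run can be replaced by the mean of its last 3 starting-material readings, with an error near 0.17 percentage points. The first readings stay out: Wednesday's run reads 1.0% at 1.00 min and Monday's 10.9% at 1.00 min, and both may still be sinking there. Let a be that mean as a fraction of the charge, and r the equivalents of partner per starting material charged. The dose constant e = ln(1/a)/r then treats the residue as a first-order decay counted in partner dose instead of time. Saturday's run reads 3.09, Monday's 2.86 at r = 0.800, and Wednesday's 2.21 at r = 2.40.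

For the next shift, this note's own reckoning: the flask has r = 1.20, and a straight line between Monday and Wednesday gives it a dose constant of 2.70. The flask should therefore hold 3.93% starting material at 10 min, with partner as the limiting reagent. Leave the clock alone: Saturday's run reads 15.9% at 0.833 min and 15.6% at 12.0 min.

The forecast differs: forward and back rates have come level, conversion 96.8%, target 4.3%, side product 92.5%, on the grounds that “I read the stop as an equilibrium rather than exhaustion”.

The flask gives: the partner has run out first, conversion 95.5%, target 5.86%, side product 81.0%.

    2 second intermediate → homo product (k = 64.0 M⁻¹ s⁻¹)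
    open intermediate + second intermediate → target (k = 34.0 M⁻¹ s⁻¹)
    starting material ⇌ open intermediate (K = 1.90, k = 0.0640 s⁻¹)
    partner → second intermediate (k = 0.470 s⁻¹)
    starting material + second intermediate → side product (k = 290 M⁻¹ s⁻¹)

Partner already stands at 0% after 1.00 min, and open intermediate holds 8.64% at 10.0 min. The flask's dose constant comes out at 2.58, against 2.70. The neighbour with 8.0 × 10⁻⁴ M starting material has r = 3.00, where the same line gives a residue of 0.278%; that neighbour holds 0.51%.

The runs are simulated for an exercise, and the scatter is random.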